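**Plan**

- Retrosynthesis: the phenol is masked as a benzyl ether and the chromone C2=C3 bond is traced back to a chroman-4-one. The pyranone ring is then cut at O1–C8a, C4–C4a and O1–C2, leaving 4,5-dimethoxybenzyne and an (E)-5-arylpent-2-enoic acid. The acid is cut at its C2=C3 bond into a 3-arylpropanal and malonic acid.
- Enabling feature: in ring A (C4a, C5, C6, C7, C8, C8a) the methoxy groups sit on C6 and C7, mirror-related across the C4a–C8a bond. C4a and C8a are therefore the two equivalent carbons of a symmetric aryne, and either orientation of insertion gives the same 6,7-dimethoxy product.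
- Forward: dihydroconiferyl alcohol, which brings the guaiacyl ring and three chain carbons, is taken to the pentenoic acid in three steps. The aryne (ring A, bought as its silyl triflate) is inserted into the acyl C–O bond and the heterocycle closes in the same flask. Dehydrogenation and debenzylation finish the route.
- Stereochemistry: the target has no stereocentre. The E geometry of the acid comes from the Doebner condensation. The C2 centre of the chromanone forms racemic and is removed when the pyranone ring is aromatized.

Key step: step 4

Remark: because the target is achiral, the chromanone of the key step is carried as the racemate and no asymmetric control is attempted.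

**Route**

Step 1
Reactants: 1 dihydroconiferyl alcohol [4-(3-hydroxypropyl)-2-methoxyphenol]
Product: 2 3-(4-benzyloxy-3-methoxyphenyl)propan-1-ol
Conditions: BnBr (1.1 equiv), K2CO3 (1.5 equiv), acetone, reflux
Reagents that add atoms: benzyl bromide, BrCc1ccccc1
Why: Williamson ether synthesis; K2CO3 deprotonates only the phenol, not the primary alcohol, so benzylation should occur at the phenolic oxygen alone.

Step 2
Reactants: 2 3-(4-benzyloxy-3-methoxyphenyl)propan-1-ol
Product: 3 3-(4-benzyloxy-3-methoxyphenyl)propanal
Conditions: TEMPO (10 mol%), PhI(OAc)2 (1.1 equiv), CH2Cl2, rt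
Reagents that add atoms: none
Why: TEMPO-catalysed (oxoammonium) oxidation of a primary alcohol with (diacetoxyiodo)benzene as terminal oxidant stops at the aldehyde in the absence of water and should leave the benzyl ether and the electron-rich arene untouched.

Step 3
Reactants: 3 3-(4-benzyloxy-3-methoxyphenyl)propanal; 4 malonic acid
Product: 6 (E)-5-(4-benzyloxy-3-methoxyphenyl)pent-2-enoic acid, via alkylidenemalonic acid 5 (not isolated)
Conditions: malonic acid (1.5 equiv), pyridine, piperidine (cat.), rt to 90 °C
Reagents that add atoms: none
Why: Knoevenagel condensation in the Doebner modification; the alkylidenemalonic acid loses CO2 in hot pyridine to give the conjugated acid, and the E alkene is expected as the thermodynamically preferred isomer.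

Step 4
Reactants: 6 (E)-5-(4-benzyloxy-3-methoxyphenyl)pent-2-enoic acid; 7 4,5-dimethoxy-2-(trimethylsilyl)phenyl trifluoromethanesulfonate
Product: 10 2-[2-(4-benzyloxy-3-methoxyphenyl)ethyl]-6,7-dimethoxychroman-4-one (racemic), via 4,5-dimethoxybenzyne 8 (not isolated), via hydroxyaryl enone 9 (not isolated)
Conditions: 7 (1.5 equiv), CsF (4 equiv), THF, 125 °C, sealed tube
Reagents that add atoms: none
Why: Fluoride removes the silyl group of 7 and triflate departs to give symmetric aryne 8; the cesium carboxylate of 6 adds to it, the ortho aryl anion so formed attacks its own ester carbonyl, and the strained four-membered alkoxide opens to the 2-acylphenoxide of 9, a net insertion of the aryne into the acyl C–O bond that forms O1–C8a and C4–C4a. The phenoxide then adds to the β-carbon of the enone in a 6-endo-trig oxa-Michael closure (O1–C2), which builds the dihydropyranone ring. The closest known reaction type is the fluoride-mediated intermolecular C–O insertion of arynes into alk-2-enoic acids that gives 4-chromanones, an acyl counterpart of aryne σ-bond insertion. The new C2 stereocentre has no controlling element, should form racemic and is erased in step 5. The selectivity required is acyl transfer in preference to protonation of the aryl anion, which would stop at the aryl ester; it is secured by the aprotic medium in which the acid exists only as its carboxylate, by the anion sitting ortho to the ester it attacks, and by heating. Regiochemistry needs no control because the two aryne carbons of 8 are equivalent through the mirror symmetry of the 4,5-dimethoxy pattern.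

Step 5
Reactants: 10 2-[2-(4-benzyloxy-3-methoxyphenyl)ethyl]-6,7-dimethoxychroman-4-one
Product: 12 2-[2-(4-benzyloxy-3-methoxyphenyl)ethyl]-6,7-dimethoxy-4H-chromen-4-one, via 3-iodochromanone 11 (not isolated)
Conditions: I2 (0.2 equiv), DMSO, 120 °C
Reagents that add atoms: none
Why: Iodine-catalysed dehydrogenation in DMSO, as used for flavanone to flavone; α-iodination at C3, loss of HI across C2–C3 driven by formation of the aromatic pyranone, and reoxidation of HI to I2 by DMSO should give the chromone and remove the C2 stereocentre.

Step 6
Reactants: 12 2-[2-(4-benzyloxy-3-methoxyphenyl)ethyl]-6,7-dimethoxy-4H-chromen-4-one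
Product: 13 2-[2-(4-hydroxy-3-methoxyphenyl)ethyl]-6,7-dimethoxy-4H-chromen-4-one
Conditions: H2 (1 atm), 10% Pd/C, EtOAc–MeOH, rt
Reagents that add atoms: none
Why: Catalytic hydrogenolysis of a benzyl aryl ether; at 1 atm and room temperature the benzylic C–O bond should cleave well before the vinylogous-ester C2=C3 bond of the chromone is reduced.

**Compound list**

1 | dihydroconiferyl alcohol, 4-(3-hydroxypropyl)-2-methoxyphenol | OCCCc1ccc(O)c(OC)c1 | starting material
2 | 3-(4-benzyloxy-3-methoxyphenyl)propan-1-ol | OCCCc1ccc(OCc2ccccc2)c(OC)c1 | intermediate
3 | 3-(4-benzyloxy-3-methoxyphenyl)propanal | O=CCCc1ccc(OCc2ccccc2)c(OC)c1 | intermediate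
4 | malonic acid | OC(=O)CC(=O)O | starting material
5 | 2-[3-(4-benzyloxy-3-methoxyphenyl)propylidene]malonic acid (not isolated) | OC(=O)C(=CCCc1ccc(OCc2ccccc2)c(OC)c1)C(=O)O | intermediate
6 | (E)-5-(4-benzyloxy-3-methoxyphenyl)pent-2-enoic acid | OC(=O)/C=C/CCc1ccc(OCc2ccccc2)c(OC)c1 | intermediate
7 | 4,5-dimethoxy-2-(trimethylsilyl)phenyl trifluoromethanesulfonate | COc1cc(OS(=O)(=O)C(F)(F)F)c([Si](C)(C)C)cc1OC | starting material
8 | 4,5-dimethoxybenzyne (not isolated) | COC1=CC#CC=C1OC | intermediate
9 | (E)-5-(4-benzyloxy-3-methoxyphenyl)-1-(2-hydroxy-4,5-dimethoxyphenyl)pent-2-en-1-one (not isolated; present as its phenoxide) | COc1cc(CC/C=C/C(=O)c2cc(OC)c(OC)cc2O)ccc1OCc1ccccc1 | intermediate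
10 | 2-[2-(4-benzyloxy-3-methoxyphenyl)ethyl]-6,7-dimethoxychroman-4-one, racemic at C2 | COc1cc(CCC2CC(=O)c3cc(OC)c(OC)cc3O2)ccc1OCc1ccccc1 | intermediate
11 | 2-[2-(4-benzyloxy-3-methoxyphenyl)ethyl]-3-iodo-6,7-dimethoxychroman-4-one, racemic mixture of diastereomers (not isolated) | COc1cc(CCC2Oc3cc(OC)c(OC)cc3C(=O)C2I)ccc1OCc1ccccc1 | intermediate
12 | 2-[2-(4-benzyloxy-3-methoxyphenyl)ethyl]-6,7-dimethoxy-4H-chromen-4-one | COc1cc(CCc2cc(=O)c3cc(OC)c(OC)cc3o2)ccc1OCc1ccccc1 | intermediate
13 | 2-[2-(4-hydroxy-3-methoxyphenyl)ethyl]-6,7-dimethoxy-4H-chromen-4-one | COc1cc(CCc2cc(=O)c3cc(OC)c(OC)cc3o2)ccc1O | target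

**Step count**

Total: 6 steps. Longest linear sequence: 6 steps, from 1 to 13.

**Steps most likely to fail**

Step 4. The aryl anion may be protonated before it transfers the acyl group, so that the sequence stops at the aryl ester. The aryne may also be consumed by arylation of the product phenoxide, and the acid may deconjugate under hot basic fluoride. The fallback sets out from aldehyde 3 and builds the same ring by a Kabbe condensation. Heating 3 with purchased 1-(2-hydroxy-4,5-dimethoxyphenyl)ethanone (CC(=O)c1cc(OC)c(OC)cc1O) and pyrrolidine in ethanol should give enamine aldol addition, dehydration to the same hydroxyaryl enone 9 and oxa-Michael closure. It comes back to the route at chromanone 10, with water as the only by-product.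

Step 5. Dehydrogenation of a 2-alkyl chromanone may be sluggish, and ring iodination of the two electron-rich arenes may compete at the temperature needed. The fallback sets out from chromanone 10 and uses a Saegusa–Ito oxidation. TMSOTf and Et3N in CH2Cl2 at 0 °C should give the silyl enol ether 2-[2-(4-benzyloxy-3-methoxyphenyl)ethyl]-6,7-dimethoxy-4-(trimethylsilyloxy)-2H-chromene F1. Treatment with Pd(OAc)2 in MeCN at rt should then give β-hydride elimination from the palladium enolate and deliver the enone. It comes back to the route at chromone 12.

Step 3. The enolizable aldehyde may undergo self-aldol condensation in the amine medium, and part of the product may form as the β,γ-unsaturated isomer. The fallback sets out from aldehyde 3 and uses a Horner–Wadsworth–Emmons olefination with triethyl phosphonoacetate (LiCl, DBU, MeCN, rt). This should give ethyl (E)-5-(4-benzyloxy-3-methoxyphenyl)pent-2-enoate F2, which is saponified with LiOH in THF–H2O. It comes back to the route at acid 6.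

**Further compounds**

F0 | step 4 | none | none
F1 | step 5 | 2-[2-(4-benzyloxy-3-methoxyphenyl)ethyl]-6,7-dimethoxy-4-(trimethylsilyloxy)-2H-chromene (racemic) | COc1cc(CCC2C=C(O[Si](C)(C)C)c3cc(OC)c(OC)cc3O2)ccc1OCc1ccccc1
F2 | step 3 | ethyl (E)-5-(4-benzyloxy-3-methoxyphenyl)pent-2-enoate | CCOC(=O)/C=C/CCc1ccc(OCc2ccccc2)c(OC)c1
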